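## The problem

Numbering used throughout: carbocycle C1 (ketone), C2, C3, C4 (methyl-bearing), C5, C6 (lactone O–CH), C7, C8 (angelate O–CH), C9, C10 (tertiary carbinol); lactone C11 (α-carbon), C12 (carbonyl), C13 (exo-methylene). Compound 31 is a ten-membered carbocycle with a Z-trisubstituted C4=C5 alkene, a C1 ketone and an α-methylene γ-lactone trans-fused across C6–C7. Four stereocentres must be delivered: the contiguous triad C6 (R), C7 (R), C8 (R) and the quaternary carbinol C10 (S). C10 is quaternary and insulated from the triad by C9, so it can neither be relayed from the triad nor steer it reliably, and is best taken from the chiral pool. Within the triad the C6 oxygen and the C7 side chain are syn (an aldol-type pair, made together) and the C6 and C8 oxygens are 1,3-anti, so a free C6 hydroxyl can direct the creation of C8; the two oxygens must then be told apart, one for the lactone and one for the angelate. The angelate (Z to E drift, Michael acceptor), the α-methylene lactone (Michael acceptor, to be unveiled last), the Z alkene (scrambled by allyl-metal or allyl-cation intermediates) and the C10 α-ketol beside a 1,3-dioxygenated chain (acyl and silyl migration) will not survive strong base, hard nucleophiles or acid. The enabling feature is that C10 bears no hydrogen, so the C1 ketone enolises only towards C2, while C3 is allylic to C4=C5: C2–C3 is a carbanion/allylic halide bond, and a sulfonyl group on C2 makes that carbanion available with carbonate.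

## Retrosynthesis

Lactone last. Compound 31 is traced to triol 28 by cutting the C12–O6 acyl bond and lowering C12 to the alcohol, then to the silyl ethers 27 and, by restoring the C2–S bond, to sulfonyl ketone 26. Storing the lactone as an allylic 1,4-diol removes the Michael acceptor that would otherwise capture the C2 carbanion. The neighbouring option, a late α-methylenation of a saturated lactone, would need enolate chemistry beside the enolisable C1/C2 ketone. The forward steps must oxidise the primary allylic C12–OH in the presence of the secondary allylic C6–OH and close onto it.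

Ring closure at C2–C3. Compound 26 is opened to the seco allylic chloride 24. Closing C1–C2 instead would need a non-stabilised sulfone carbanion beside esters. Closing C3–C4 or C5–C6 would put alkene geometry or a new stereocentre at risk in the ring-forming event. Precursor 24 is acyclic with all four permanent stereocentres, the Z alkene and the angelate in place. The forward reaction has to favour C- over O-alkylation, SN2 over SN2' and ring closure over oligomerisation.

Sulfone, angelate and chloride. Compound 24 comes from allylic alcohol 22, this from PMB ether 21, and 21 from alcohol 19 and angelic acid 20. The C1–C2 bond of 19 is cut to methyl phenyl sulfone 18 and γ-lactone 17. The lactone is both the activated form of C1 and the protecting group of the C8 oxygen, so its opening frees exactly the hydroxyl that takes the angelate. The order is fixed: the lithiated sulfone tolerates no ester, so the sulfone precedes the angelate; the chloride comes last because it would alkylate the sulfone anion.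

C8 and the differentiation of the oxygens. Lactone 17 is the bis-silyl ether of 16, which is traced (through diol 15) to β-hydroxy ketone 14 by cutting C8–H and the C1–O8 lactone bond. A C6–OH-directed reduction gives the 1,3-anti relationship; only the new C8 hydroxyl can reach C1 in a five-membered ring, so lactonisation tells the C8 oxygen from the C6 oxygen without a protecting-group step. Creating C8 directly in a C7–C8 bond formation would need an anti-aldol, or an allylation whose chair transition state is expected to give the C8 epimer.

C6–C7 by syn aldol. Compound 14 is cut into allyl ketone 12 and Z-enal 6. The C6 oxygen and the C7 side chain are a syn aldol pair, and the ketone partner keeps C8 at the oxidation level needed for the directed reduction. The forward step requires enolisation at C7 and not at C9, a Z-enolate, and facial control by the boron ligands, since the C10 centre of 12 is too remote to help.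

C7–C8 and the chiral pool. Ketone 12 is cut at C7–C8 into the acid chloride 11 of dioxolanone acid 8 and allylsilane 10. Acid 8 is (S)-citramalic acid 7 with C1 and the C10 hydroxyl masked in one ring and the C8 carboxyl free. Silane 10 is the silyl ether of alcohol 9 and supplies C7, C11, C12 and C13 with the exo-methylene already in place. Ketone formation by acylation avoids a free C8 hydroxyl at this stage, which would lactonise prematurely.

The Z C3–C6 unit. Enal 6 is traced through alcohol 5 and enoate 4 to ynoate 3, made from propargyl ether 2 and propargyl alcohol 1. Syn carbocupration of 3 sets the C4 methyl group and the Z geometry in one step. The C3 oxygen carries from the start a PMB group that can be removed late in the presence of every silyl ether.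

## Roads not taken

Alternative 1: the cut is C5–C6 together with the lactone C–O bond. In the forward step CrCl2 with catalytic NiCl2 would turn the Z-alkenyl iodide of the open-chain aldehyde ester A1 into an alkenylchromium that adds to the C6 aldehyde. The resulting alkoxide would close onto the C12 methyl ester to give lactone A2. Its merits are real: ring closure, lactone formation and the C6 centre in one operation, retention of the Z geometry in the alkenylchromium, tolerance of esters, and no sulfone to install and remove. As a medium-ring closure it is at least as well established as the chosen one. Its weak points here are as follows.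
- C6 would be created during ring closure under the control of C7 alone, without a reliable model, and the wrong epimer gives the cis-lactone.
- The aldehyde of A1 has an epimerisable C7 with a β-oxygen at C8.
- The C1 ketone sits where a five-membered closure from C5 is possible.
- A2 still lacks C13, so an α-methylenation beside a ketone enolisable at C2 remains.

The chosen plan fixes all four permanent stereocentres before cyclisation and creates only a transient one, at the price of sulfone handling and three closing steps.

Alternative 2: a transannular C1–C5 bond is added in the retrosynthetic direction. The hydroazulene A3, a C1 tertiary alcohol with a C4 stannyl group, would be oxidised by PhI(OAc)2 (trivalent iodine). The C1–C5 bond would break in a Grob fragmentation to give the ten-membered ketone A4 with the C4=C5 alkene. This avoids any entropically costly cyclisation and any high dilution. The alkene geometry follows stereospecifically from the substrate, and the α-methylene lactone can already be present, so A4 is only an acetonide cleavage and an angeloylation away from 31. In the ring-forming event and in the endgame this road is better than the chosen one. Against it stands the precursor: A3 needs seven stereocentres, among them a tertiary stannane at C4 in a defined relation to C5 and C1. Three of these are destroyed in the key step, and a wrong relative configuration gives the E alkene. Building that bicycle with the 6,12-lactone and the C8/C10 oxygens is a larger task than the target. The chosen plan makes only the four centres that remain.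

Alternative 3: the cut is C3–C4. Zerovalent palladium, from Pd(OAc)2 and a bulky phosphine, would insert into the C4–I bond of the cyclopropanol iodide A5. The cyclopropanol would open by β-carbon elimination to a C3 alkylpalladium, and reductive elimination would close the ring and create the C1 ketone in A6. The merits: the ketone and C2–C3 come from a cyclopropanol made from the citramalate ester, no sulfone is needed, the lactone tolerates the conditions, and the alkenylpalladium keeps the Z geometry. On paper it is shorter and more atom-economical than the chosen plan. The weak points: the reductive elimination must occur from an eleven-membered palladacycle, for which there is no close precedent. β-Hydride elimination of the C3 alkylpalladium to the C2=C3 enone is the usual competitor and gains if reductive elimination is slow. A6 still needs α-methylenation and an exchange of the C8 silyl ether for the angelate. The chosen plan sets a classical SN2 closure with precedent in medium carbocycles against the one step it loses to desulfonylation.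

Key step: step 16

## Route

Assumption: (−)-Ipc2BOTf (from (+)-α-pinene) is taken to direct the Z-enolate of 12 to the Si face of aldehyde 6, the sense shown by the related Ipc2B allylborations; if the opposite sense is found, (+)-Ipc2BOTf is used and nothing else changes.

Step 1
Reactants: 1 prop-2-yn-1-ol
Product: 2 1-methoxy-4-[(prop-2-yn-1-yloxy)methyl]benzene
Conditions: NaH, PMBCl, Bu4NI (cat.), THF/DMF, 0 °C to rt
Reagents that add atoms: 4-methoxybenzyl chloride, COc1ccc(CCl)cc1
Why: Williamson ether synthesis; one equivalent of NaH forms the alkoxide and not the acetylide, and the benzylic chloride alkylates it.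

Step 2
Reactants: 2 1-methoxy-4-[(prop-2-yn-1-yloxy)methyl]benzene
Product: 3 methyl 4-[(4-methoxybenzyl)oxy]but-2-ynoate
Conditions: n-BuLi, THF, −78 °C; ClCO2Me, −78 to 0 °C
Reagents that add atoms: methyl chloroformate, COC(=O)Cl
Why: C-acylation of the lithium acetylide with a chloroformate gives the ynoate; the PMB ether is inert.

Step 3
Reactants: 3 methyl 4-[(4-methoxybenzyl)oxy]but-2-ynoate
Product: 4 methyl (2Z)-4-[(4-methoxybenzyl)oxy]-3-methylbut-2-enoate
Conditions: Me2CuLi (from MeLi, CuI), THF, −78 °C; MeOH then aq. NH4Cl at −78 °C
Reagents that add atoms: lithium dimethylcuprate, [Li+].C[Cu-]C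
Why: Syn carbocupration of the ynoate with cold protonation delivers methyl and hydrogen cis, which places CH2OPMB cis to the ester (2Z); this sets the C4 methyl group and the C4=C5 geometry.

Step 4
Reactants: 4 methyl (2Z)-4-[(4-methoxybenzyl)oxy]-3-methylbut-2-enoate
Product: 5 (2Z)-4-[(4-methoxybenzyl)oxy]-3-methylbut-2-en-1-ol
Conditions: i-Bu2AlH (2.2 equiv), CH2Cl2, −78 °C; aq. potassium sodium tartrate
Reagents that add atoms: none
Why: 1,2-Reduction of an enoate by i-Bu2AlH to the allylic alcohol; no conjugate reduction or change of alkene geometry is expected at −78 °C.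

Step 5
Reactants: 5 (2Z)-4-[(4-methoxybenzyl)oxy]-3-methylbut-2-en-1-ol
Product: 6 (2Z)-4-[(4-methoxybenzyl)oxy]-3-methylbut-2-enal
Conditions: Dess–Martin periodinane, NaHCO3, CH2Cl2, 0 °C
Reagents that add atoms: none
Why: Buffered Dess–Martin oxidation of a primary allylic alcohol; neutral cold conditions should avoid Z to E isomerisation of the enal, which is used without storage.

Step 6
Reactants: 7 (S)-citramalic acid
Product: 8 [(4S)-2,2,4-trimethyl-5-oxo-1,3-dioxolan-4-yl]acetic acid
Conditions: 2,2-dimethoxypropane, p-TsOH (cat.), rt
Reagents that add atoms: 2,2-dimethoxypropane, COC(C)(C)OC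
Why: Acid-catalysed acetalisation; the α-hydroxy acid closes the five-membered dioxolanone in preference to the six-membered alternative, masking C1 and the C10 hydroxyl and leaving the C8 carboxyl free; C10 (S) is untouched.

Step 7
Reactants: 9 2-[(trimethylsilyl)methyl]prop-2-en-1-ol
Product: 10 tert-butyldimethyl({2-[(trimethylsilyl)methyl]prop-2-en-1-yl}oxy)silane
Conditions: TBSCl, imidazole, CH2Cl2, 0 °C to rt
Reagents that add atoms: tert-butyldimethylsilyl chloride, CC(C)(C)[Si](C)(C)Cl
Why: Silylation of a primary allylic alcohol gives the 2-substituted allylsilane that carries C7, C11, C12 and C13.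

Step 8
Reactants: 8 [(4S)-2,2,4-trimethyl-5-oxo-1,3-dioxolan-4-yl]acetic acid; 10 tert-butyldimethyl({2-[(trimethylsilyl)methyl]prop-2-en-1-yl}oxy)silane
Product: 12 allyl ketone (10S) with C8 ketone and C12 OTBS, via acid chloride 11 (not isolated)
Conditions: (COCl)2, DMF (cat.), CH2Cl2, 0 °C to rt, evaporate; 10, TiCl4, CH2Cl2, −78 °C
Reagents that add atoms: none
Why: Acid chloride formation, then Hosomi–Sakurai-type acylation of the allylsilane: the activated acyl group attacks the CH2 terminus and loss of the silyl group regenerates the 1,1-disubstituted alkene, forming C7–C8 as a β,γ-unsaturated ketone; −78 °C and neutral work-up should keep the alkene out of conjugation and the dioxolanone intact.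

Step 9
Reactants: 12 allyl ketone (10S); 6 (2Z)-4-[(4-methoxybenzyl)oxy]-3-methylbut-2-enal
Product: 14 syn-aldol adduct (6R,7S,10S), via boron enolate 13 (not isolated)
Conditions: (−)-Ipc2BOTf, i-Pr2NEt, CH2Cl2, −78 °C; 6, −78 to −20 °C; H2O2, MeOH, pH 7 buffer, 0 °C
Reagents that add atoms: none
Why: Boron aldol of an Ipc2B enolate: enolisation is expected at the more acidic and less hindered C7 (C9 is neopentyl) to give the Z-enolate, whose chair transition state gives the syn C6/C7 pair; the Ipc ligands are expected to select the aldehyde Si face, setting C6 (R) and C7 (7S by CIP here, the same spatial arrangement as 7R in 31).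

Step 10
Reactants: 14 syn-aldol adduct (6R,7S,10S)
Product: 16 γ-lactone diol (6R,7S,8R,10S), via anti-diol 15 (not isolated)
Conditions: Me4NBH(OAc)3, MeCN/AcOH, −30 °C; then PPTS (cat.), toluene, 50 °C
Reagents that add atoms: none
Why: Evans–Saksena reduction: the C6 hydroxyl binds the acetoxyborohydride and delivers hydride intramolecularly through a chair, which should give the 1,3-anti diol and so C8 (R); the new γ-hydroxyl then transacylates the dioxolanone with loss of acetone to the five-membered lactone, which tells the C8 oxygen from the C6 oxygen.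

Step 11
Reactants: 16 γ-lactone diol (6R,7S,8R,10S)
Product: 17 bis(triethylsilyl) ether (6R,7R,8R,10S)
Conditions: Et3SiOTf (3 equiv), 2,6-lutidine, CH2Cl2, −78 to 0 °C
Reagents that add atoms: triethylsilyl trifluoromethanesulfonate, CC[Si](CC)(CC)OS(=O)(=O)C(F)(F)F
Why: Silyl triflate silylation of the secondary allylic C6–OH and the tertiary C10–OH in one operation; the lactone α-carbon is quaternary, so enolisation cannot interfere.

Step 12
Reactants: 17 bis(triethylsilyl) ether (6R,7R,8R,10S); 18 methyl phenyl sulfone
Product: 19 C8-hydroxy β-keto sulfone (6R,7R,8R,10S)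
Conditions: 18 (3 equiv), n-BuLi, THF, −78 °C; then 17, −78 to −40 °C; aq. NH4Cl
Reagents that add atoms: none
Why: Claisen-type acylation of the lithiated sulfone by the lactone forms C1–C2; the β-keto sulfone is deprotonated at once by a second equivalent, which prevents a second addition, and the C8 oxygen is released as the only free hydroxyl.

Step 13
Reactants: 19 C8-hydroxy β-keto sulfone (6R,7R,8R,10S); 20 angelic acid
Product: 21 C8 angelate (6R,7R,8R,10S)
Conditions: 20, 2,4,6-trichlorobenzoyl chloride, Et3N, toluene, rt; then 19, toluene, 80 °C
Reagents that add atoms: none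
Why: Yamaguchi-type esterification through the mixed 2,4,6-trichlorobenzoic anhydride without a nucleophilic catalyst, conditions that transfer the angeloyl group without Z to E isomerisation; C8–OH is the only hydroxyl.

Step 14
Reactants: 21 C8 angelate (6R,7R,8R,10S)
Product: 22 C3 allylic alcohol (6R,7R,8R,10S)
Conditions: DDQ, CH2Cl2/pH 7 buffer, 0 °C
Reagents that add atoms: none
Why: Oxidative PMB cleavage (hydride abstraction by DDQ, hydrolysis of the oxocarbenium ion); silyl ethers, angelate and keto sulfone are inert, and the buffer protects the triethylsilyl ethers.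

Step 15
Reactants: 22 C3 allylic alcohol (6R,7R,8R,10S)
Product: 24 seco β-keto sulfone Z-allylic chloride (6R,7R,8R,10S), via allylic mesylate 23 (not isolated)
Conditions: MsCl, 2,4,6-collidine, LiCl, DMF, 0 °C
Reagents that add atoms: lithium chloride, [Li+].[Cl-]
Why: Mesylation and in situ SN2 displacement by chloride at the primary allylic carbon, without allylic transposition and with a base too weak to deprotonate the keto sulfone; the Z geometry is untouched.

Step 16
Reactants: 24 seco β-keto sulfone Z-allylic chloride (6R,7R,8R,10S)
Product: 26 ten-membered 2-(phenylsulfonyl) ketone (6R,7R,8R,10S; C2 epimers), via caesium enolate 25 (not isolated)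
Conditions: Cs2CO3 (3 equiv), DMF, slow addition of 24 to 0.002 M, 25–40 °C
Reagents that add atoms: none
Why: Cs2CO3 deprotonates C2 (pKa about 12), the only enolisable position of the C1 ketone because C10 is quaternary, to give the caesium enolate. Its carbanion carbon displaces chloride at the primary allylic C3 in an intramolecular SN2 reaction and forms C2–C3. The closest known reaction type is the high-dilution cyclisation of sulfone-stabilised carbanions onto allylic halides used for medium and large carbocycles. The ten-membered carbocycle closes in the exo-tet mode. The new C2 stereocentre is not controlled and need not be, since both epimers give the same methylene in step 17. C- over O-alkylation is favoured by the soft delocalised carbanion, the soft allylic chloride and the loose caesium ion pair in DMF; SN2 over SN2' by the unhindered primary terminus against the substituted C5; ring closure over oligomerisation by dilution and by the Z alkene and the quaternary C10, which bring the chain ends together. No allyl-metal intermediate is formed, so the Z geometry is inherited, and carbonate is mild towards the angelate and the silyl ethers. The lactone is still masked as a bis-silylated allylic diol, so no Michael acceptor competes for the carbanion.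

Step 17
Reactants: 26 ten-membered 2-(phenylsulfonyl) ketone (6R,7R,8R,10S; C2 epimers)
Product: 27 ten-membered ketone (6R,7R,8R,10S)
Conditions: SmI2 (2.2 equiv), THF/MeOH, −78 °C
Reagents that add atoms: none
Why: Reductive desulfonylation of an α-sulfonyl ketone by single-electron transfer: the ketyl expels sulfinate and the samarium enolate is protonated by methanol; both C2 epimers converge, and low temperature with a small excess should spare the α-silyloxy ketone and the angelate.

Step 18
Reactants: 27 ten-membered ketone (6R,7R,8R,10S)
Product: 28 triol (6R,7S,8R,10S)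
Conditions: HF·pyridine, pyridine, THF, 0 °C to rt
Reagents that add atoms: none
Why: Fluoride cleavage of the three silyl ethers under buffered acidic conditions, chosen over basic fluoride to avoid 1,3-migration of the angelate to the free C6 hydroxyl.

Step 19
Reactants: 28 triol (6R,7S,8R,10S)
Product: 31 target lactone (6R,7R,8R,10S), via hydroxy enal 29 (not isolated), via lactol 30 (not isolated)
Conditions: TEMPO (cat.), PhI(OAc)2, CH2Cl2, rt
Reagents that add atoms: none
Why: Oxoammonium (TEMPO) oxidation, selective for the primary allylic C12–OH, gives the enal; the C6 hydroxyl closes the five-membered lactol, which is oxidised to the lactone. The trans ring fusion follows from the C6/C7 configuration, and the tertiary C10–OH is inert.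

## Compound list

1 | prop-2-yn-1-ol | C#CCO | starting material
2 | 1-methoxy-4-[(prop-2-yn-1-yloxy)methyl]benzene | C#CCOCc1ccc(OC)cc1 | intermediate
3 | methyl 4-[(4-methoxybenzyl)oxy]but-2-ynoate | COC(=O)C#CCOCc1ccc(OC)cc1 | intermediate
4 | methyl (2Z)-4-[(4-methoxybenzyl)oxy]-3-methylbut-2-enoate | COC(=O)/C=C(/C)COCc1ccc(OC)cc1 | intermediate
5 | (2Z)-4-[(4-methoxybenzyl)oxy]-3-methylbut-2-en-1-ol | OC/C=C(/C)COCc1ccc(OC)cc1 | intermediate
6 | (2Z)-4-[(4-methoxybenzyl)oxy]-3-methylbut-2-enal (C3–C6 unit, C6 aldehyde) | O=C/C=C(/C)COCc1ccc(OC)cc1 | intermediate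
7 | (S)-citramalic acid, (2S)-2-hydroxy-2-methylbutanedioic acid | OC(=O)[C@@](C)(O)CC(=O)O | starting material
8 | [(4S)-2,2,4-trimethyl-5-oxo-1,3-dioxolan-4-yl]acetic acid | O=C1OC(C)(C)O[C@@]1(C)CC(=O)O | intermediate
9 | 2-[(trimethylsilyl)methyl]prop-2-en-1-ol | C=C(CO)C[Si](C)(C)C | starting material
10 | tert-butyldimethyl({2-[(trimethylsilyl)methyl]prop-2-en-1-yl}oxy)silane | C=C(CO[Si](C)(C)C(C)(C)C)C[Si](C)(C)C | intermediate
11 | [(4S)-2,2,4-trimethyl-5-oxo-1,3-dioxolan-4-yl]acetyl chloride | O=C1OC(C)(C)O[C@@]1(C)CC(=O)Cl | intermediate (not isolated)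
12 | (5S)-5-[4-({[tert-butyl(dimethyl)silyl]oxy}methyl)-2-oxopent-4-en-1-yl]-2,2,5-trimethyl-1,3-dioxolan-4-one (C8 ketone, C7 methylene, C11=C13, C12 OTBS, 10S) | O=C1OC(C)(C)O[C@@]1(C)CC(=O)CC(=C)CO[Si](C)(C)C(C)(C)C | intermediate
13 | (Z)-enol diisopinocampheylborinate of 12 (C7=C8, O–B(Ipc)2 on C8, Ipc from (+)-α-pinene) | O=C1OC(C)(C)O[C@@]1(C)C/C(OB([C@@H]2C[C@@H]3C[C@H]([C@H]2C)C3(C)C)[C@@H]2C[C@@H]3C[C@H]([C@H]2C)C3(C)C)=C/C(=C)CO[Si](C)(C)C(C)(C)C | intermediate (not isolated)
14 | syn-aldol adduct (6R,7S,10S; 4Z): C8 ketone, C6 OH, C3 OPMB, C12 OTBS, C1/C10 dioxolanone | O=C1OC(C)(C)O[C@@]1(C)CC(=O)[C@@H](C(=C)CO[Si](C)(C)C(C)(C)C)[C@H](O)/C=C(/C)COCc1ccc(OC)cc1 | intermediate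
15 | anti-1,3-diol (6R,7R,8R,10S; 4Z): C6 OH, C8 OH, dioxolanone intact | O=C1OC(C)(C)O[C@@]1(C)C[C@@H](O)[C@@H](C(=C)CO[Si](C)(C)C(C)(C)C)[C@H](O)/C=C(/C)COCc1ccc(OC)cc1 | intermediate (not isolated)
16 | γ-lactone diol (6R,7S,8R,10S; 4Z): C1(=O)–O–C8 five-membered lactone, C6 OH, C10 OH, C3 OPMB, C12 OTBS | O=C1[C@@](C)(O)C[C@@H](O1)[C@@H](C(=C)CO[Si](C)(C)C(C)(C)C)[C@H](O)/C=C(/C)COCc1ccc(OC)cc1 | intermediate
17 | bis(triethylsilyl) ether of 16 (6R,7R,8R,10S; 4Z): C6 OTES, C10 OTES | O=C1[C@@](C)(O[Si](CC)(CC)CC)C[C@@H](O1)[C@@H](C(=C)CO[Si](C)(C)C(C)(C)C)[C@H](O[Si](CC)(CC)CC)/C=C(/C)COCc1ccc(OC)cc1 | intermediate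
18 | methyl phenyl sulfone | CS(=O)(=O)c1ccccc1 | starting material
19 | C8-hydroxy β-keto sulfone (6R,7R,8R,10S; 4Z): C2 SO2Ph, C1 ketone, C10 OTES, C8 OH, C6 OTES, C12 OTBS, C3 OPMB | O=S(=O)(c1ccccc1)CC(=O)[C@@](C)(O[Si](CC)(CC)CC)C[C@@H](O)[C@@H](C(=C)CO[Si](C)(C)C(C)(C)C)[C@H](O[Si](CC)(CC)CC)/C=C(/C)COCc1ccc(OC)cc1 | intermediate
20 | angelic acid, (2Z)-2-methylbut-2-enoic acid | C/C=C(/C)C(=O)O | starting material
21 | C8 angelate of 19 (6R,7R,8R,10S; 4Z) | O=S(=O)(c1ccccc1)CC(=O)[C@@](C)(O[Si](CC)(CC)CC)C[C@@H](OC(=O)/C(C)=C\C)[C@@H](C(=C)CO[Si](C)(C)C(C)(C)C)[C@H](O[Si](CC)(CC)CC)/C=C(/C)COCc1ccc(OC)cc1 | intermediate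
22 | C3 allylic alcohol (6R,7R,8R,10S; 4Z), PMB removed | O=S(=O)(c1ccccc1)CC(=O)[C@@](C)(O[Si](CC)(CC)CC)C[C@@H](OC(=O)/C(C)=C\C)[C@@H](C(=C)CO[Si](C)(C)C(C)(C)C)[C@H](O[Si](CC)(CC)CC)/C=C(/C)CO | intermediate
23 | C3 allylic mesylate of 22 | O=S(=O)(c1ccccc1)CC(=O)[C@@](C)(O[Si](CC)(CC)CC)C[C@@H](OC(=O)/C(C)=C\C)[C@@H](C(=C)CO[Si](C)(C)C(C)(C)C)[C@H](O[Si](CC)(CC)CC)/C=C(/C)COS(C)(=O)=O | intermediate (not isolated)
24 | seco β-keto sulfone Z-allylic chloride (6R,7R,8R,10S; 4Z), key-step precursor | O=S(=O)(c1ccccc1)CC(=O)[C@@](C)(O[Si](CC)(CC)CC)C[C@@H](OC(=O)/C(C)=C\C)[C@@H](C(=C)CO[Si](C)(C)C(C)(C)C)[C@H](O[Si](CC)(CC)CC)/C=C(/C)CCl | intermediate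
25 | caesium enolate of 24 (carbanion at C2) | O=S(=O)(c1ccccc1)[CH-]C(=O)[C@@](C)(O[Si](CC)(CC)CC)C[C@@H](OC(=O)/C(C)=C\C)[C@@H](C(=C)CO[Si](C)(C)C(C)(C)C)[C@H](O[Si](CC)(CC)CC)/C=C(/C)CCl.[Cs+] | intermediate (not isolated)
26 | ten-membered 2-(phenylsulfonyl) ketone (6R,7R,8R,10S; 4Z; both C2 epimers): C6 OTES, C10 OTES, C12 OTBS, C8 angelate | O=C1C(S(=O)(=O)c2ccccc2)C/C(C)=C\[C@@H](O[Si](CC)(CC)CC)[C@H](C(=C)CO[Si](C)(C)C(C)(C)C)[C@H](OC(=O)/C(C)=C\C)C[C@]1(C)O[Si](CC)(CC)CC | intermediate
27 | ten-membered ketone (6R,7R,8R,10S; 4Z), desulfonylated | O=C1CC/C(C)=C\[C@@H](O[Si](CC)(CC)CC)[C@H](C(=C)CO[Si](C)(C)C(C)(C)C)[C@H](OC(=O)/C(C)=C\C)C[C@]1(C)O[Si](CC)(CC)CC | intermediate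
28 | triol (6R,7S,8R,10S; 4Z): C6 OH, C10 OH, C12 OH, C8 angelate | O=C1CC/C(C)=C\[C@@H](O)[C@H](C(=C)CO)[C@H](OC(=O)/C(C)=C\C)C[C@]1(C)O | intermediate
29 | C12 aldehyde (hydroxy enal; 6R,7S,8R,10S) | O=C1CC/C(C)=C\[C@@H](O)[C@H](C(=C)C=O)[C@H](OC(=O)/C(C)=C\C)C[C@]1(C)O | intermediate (not isolated)
30 | 6,12-lactol (6R,7R,8R,10S; both C12 epimers) | O=C1CC/C(C)=C\[C@H]2OC(O)C(=C)[C@@H]2[C@H](OC(=O)/C(C)=C\C)C[C@]1(C)O | intermediate (not isolated)
31 | CNP0345906.2: (6R,7R,8R,10S,4Z)-8-angeloyloxy-10-hydroxy-1-oxogermacra-4,11(13)-dien-12,6-olide | C=C1C(=O)O[C@@H]2/C=C(/C)CCC(=O)[C@@](C)(O)C[C@@H](OC(=O)/C(C)=C\C)[C@@H]12 | target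

## Step count and least certain steps

Total step count: 19. Longest linear sequence: 16 steps (steps 1–5 and 9–19, from 1 to 31).

Step 16 (key step). The likely failure is intermolecular alkylation to oligomers, together with O-alkylation of the ambident enolate, both competing with the entropically demanding ten-membered C-alkylation. A slow closure would also give the base time to isomerise the angelate. Fallback: alcohol 22 is converted into the methyl carbonate F1 (ClCO2Me, pyridine). F1 is then treated with zerovalent palladium (Pd(PPh3)4, THF, high dilution, 60 °C). Ionisation gives an allylpalladium complex, the methoxide released deprotonates the keto sulfone, and attack at the less hindered C3 terminus forms the same C2–C3 bond and returns to 26. This Tsuji–Trost closure is a different mechanism with a record for sulfone-stabilised nucleophiles in ring formation. Its price is that interconversion of the allyl complex can erode the Z geometry, which would have to be checked.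

Step 9. The likely failure is poor facial selectivity of the boron enolate, because the ligand has to overrule a ketone whose only stereocentre is remote. Slow addition to the hindered Z-enal would in addition leave time for the β,γ-alkene to move into conjugation. Fallback: 12 and 6 are combined through the dibutylboron enolate (n-Bu2BOTf, i-Pr2NEt), which gives only the syn pair without facial preference. Because C10 is fixed, 14 and its (6S,7R) isomer F2 are diastereomers. They are separated by chromatography, and the route continues from 14; control by the reagent is replaced by resolution on the chiral-pool centre.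

Step 8. The likely failure is Lewis-acid opening of the dioxolanone or loss of the silyl ether, and migration of the new double bond into conjugation with the ketone. Fallback: the free carboxyl of 8 is reduced with BH3·SMe2 to the alcohol F3. Dess–Martin oxidation gives the aldehyde F4, and BF3·OEt2-mediated Hosomi–Sakurai allylation with 10 gives the homoallylic alcohol F5 (C8 epimers, of no consequence). Immediate Dess–Martin oxidation returns to 12; F5 must not be stored, since its hydroxyl can close onto the dioxolanone.

Step 13 (with step 12). The likely failure is ring–chain tautomerism of the γ-hydroxy ketone to its cyclic hemiketal, followed by dehydration. Acylation at the acidic C2 or at its enol oxygen, silyl migration to the C8 alkoxide during step 12, and Z to E drift of the angeloyl group are further risks. Fallback: lactone 17 is reduced with i-Bu2AlH at −78 °C to the lactol F6. Lithiated 18 adds to its open aldehyde form and gives the diol F7. The C8 hydroxyl, less hindered than the C1 hydroxyl beside the quaternary C10, is angeloylated under the conditions of step 13 to F8. Dess–Martin oxidation of the C1 carbinol gives 21; in this order the keto sulfone exists only after the C8 oxygen is acylated.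

## Further compounds

F1 | step 16 | methyl carbonate of 22 at C3 (C3–OCO2Me; 6R,7R,8R,10S) | O=S(=O)(c1ccccc1)CC(=O)[C@@](C)(O[Si](CC)(CC)CC)C[C@@H](OC(=O)/C(C)=C\C)[C@@H](C(=C)CO[Si](C)(C)C(C)(C)C)[C@H](O[Si](CC)(CC)CC)/C=C(/C)COC(=O)OC
F2 | step 9 | (6S,7R,10S) syn diastereomer of 14 | O=C1OC(C)(C)O[C@@]1(C)CC(=O)[C@H](C(=C)CO[Si](C)(C)C(C)(C)C)[C@@H](O)/C=C(/C)COCc1ccc(OC)cc1
F3 | step 8 | (5S)-5-(2-hydroxyethyl)-2,2,5-trimethyl-1,3-dioxolan-4-one | O=C1OC(C)(C)O[C@@]1(C)CCO
F4 | step 8 | [(4S)-2,2,4-trimethyl-5-oxo-1,3-dioxolan-4-yl]acetaldehyde | O=C1OC(C)(C)O[C@@]1(C)CC=O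
F5 | step 8 | C8 carbinol corresponding to 12 (both C8 epimers, 10S) | O=C1OC(C)(C)O[C@@]1(C)CC(O)CC(=C)CO[Si](C)(C)C(C)(C)C
F6 | step 13 | C1 lactol from 17 (6R,7R,8R,10S; both C1 epimers) | OC1[C@@](C)(O[Si](CC)(CC)CC)C[C@@H](O1)[C@@H](C(=C)CO[Si](C)(C)C(C)(C)C)[C@H](O[Si](CC)(CC)CC)/C=C(/C)COCc1ccc(OC)cc1
F7 | step 13 | C1,C8-diol β-hydroxy sulfone (6R,7R,8R,10S; both C1 epimers) | O=S(=O)(c1ccccc1)CC(O)[C@@](C)(O[Si](CC)(CC)CC)C[C@@H](O)[C@@H](C(=C)CO[Si](C)(C)C(C)(C)C)[C@H](O[Si](CC)(CC)CC)/C=C(/C)COCc1ccc(OC)cc1
F8 | step 13 | C8 angelate of F7 with free C1 hydroxyl | O=S(=O)(c1ccccc1)CC(O)[C@@](C)(O[Si](CC)(CC)CC)C[C@@H](OC(=O)/C(C)=C\C)[C@@H](C(=C)CO[Si](C)(C)C(C)(C)C)[C@H](O[Si](CC)(CC)CC)/C=C(/C)COCc1ccc(OC)cc1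
A1 | alternative 1 | open-chain Z-alkenyl iodide (C5) with C6 aldehyde, C12 methyl ester, C1 ketone and C8/C10 acetonide | I/C=C(/C)CCC(=O)[C@@](C)(O1)C[C@@H](OC1(C)C)[C@@H](CC(=O)OC)C=O
A2 | alternative 1 | ten-membered Z-ene ketone fused to the trans-lactone (C11 methylene), C8/C10 acetonide | C1C(=O)O[C@@H]2/C=C(/C)CCC(=O)[C@@](C)(O3)C[C@@H](OC3(C)C)[C@@H]12
A3 | alternative 2 | hydroazulene C1 tertiary alcohol with C4 tributylstannyl group, α-methylene lactone and C8/C10 acetonide (C1, C4, C5 configured for anti-periplanar fragmentation to the Z alkene) | C=C1C(=O)O[C@@H]2C3C(C)([Sn](CCCC)(CCCC)CCCC)CCC3(O)[C@@](C)(O4)C[C@@H](OC4(C)C)[C@@H]12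
A4 | alternative 2 | ten-membered Z-ene ketone α-methylene lactone with C8/C10 acetonide | C=C1C(=O)O[C@@H]2/C=C(/C)CCC(=O)[C@@](C)(O3)C[C@@H](OC3(C)C)[C@@H]12
A5 | alternative 3 | trans-lactone carrying the Z C4 alkenyl iodide and the C1 cyclopropanol, C8 OTBS, C10 OTES | I/C(C)=C\[C@H]1OC(=O)C[C@@H]1[C@H](O[Si](C)(C)C(C)(C)C)C[C@](C)(O[Si](CC)(CC)CC)C1(O)CC1
A6 | alternative 3 | ten-membered Z-ene ketone fused to the trans-lactone (C11 methylene), C8 OTBS, C10 OTES | C1C(=O)O[C@@H]2/C=C(/C)CCC(=O)[C@@](C)(O[Si](CC)(CC)CC)C[C@@H](O[Si](C)(C)C(C)(C)C)[C@@H]12
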